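## The problem

Juglanin A (16) is a diaryl ether heptanoid with no stereocentre, so the whole difficulty lies in its connectivity. It is a 15-membered oxa-meta,para-cyclophane: anisole ring A is bridged across a meta pair (a4 carries C1 of the chain, a6 the ether oxygen, and the a1 methoxy is ortho to that oxygen), phenol ring B is bridged across a para pair (b1 carries the ether oxygen, b4 carries C7), and the chain C1–C7 holds a ketone at C3. Ring B is contiguously tetrasubstituted (b1 aryloxy, b6 methoxy, b5 hydroxy, b4 alkyl), so three oxygens on neighbouring carbons must be told apart, and the diaryl ether joins two carbons that each have a methoxy neighbour. Because the para bridge forces ring B out of its relaxed position, any ring closure competes with dimerisation and should be run dilute and be irreversible. The groups that dislike rough treatment are the free guaiacol-type phenol (oxidants, hot base with air) and the enolisable dialkyl ketone, which would pull a nearby double bond into conjugation. Since there is nothing stereochemical to relay, a racemic carbinol at C3 and an alkene of mixed geometry may be carried, provided both are erased at the end. The feature that opens the route is the C5–C6 bond in the middle of the methylene run C4–C7: C7 sits on b4 next to the b5 oxygen, exactly where an aromatic Claisen rearrangement places an allyl group, and C5 is two carbons from C3, so an allyl nucleophile added to a C3 aldehyde supplies C4, C5 and a second terminal CH2.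

## Retrosynthesis

Endgame adjustments (16 from 15 from 14). No skeletal bond is cut. The C5–C6 single bond is traced back to a double bond, the b5 phenol to its benzyl ether, and the C3 ketone to a carbinol. One hydrogenation of 15 should saturate the alkene and free the phenol together. The oxidation of 14 to 15 is placed before it because the free phenol would not tolerate the oxidant. Keeping C3 as a carbinol during ring closure avoids a β,γ-unsaturated ketone in the presence of the metathesis catalyst and needs no ketal.

Ring opening at C5=C6 (14 from 13). The macrocycle is cut at C5=C6, which is formed in the forward sense by ring-closing olefin metathesis with loss of the two terminal methylene groups as a gas. Three neighbouring cuts were weighed against it. A cut at C6=C7 would need a styrene on ring B and would put a conjugated, ring-flattening alkene into the bridge. A cut at C4=C5 would need an electron-poor vinyl ketone partner. A cut at the a6–O bond would mean closing the ring by copper-mediated etherification at high temperature and high dilution. C5=C6 instead joins two monosubstituted, unconjugated alkenes, each insulated by one CH2. The precursor 13 is an acyclic diaryl ether with two allyl-derived arms. The forward step must make cyclisation beat oligomerisation and must not let either alkene migrate.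

Ring A arm (13 from 11 and 12, 11 from 10). The C3–C4 bond is cut, giving aldehyde 11 and allylmagnesium bromide 12. The aldehyde goes back to methyl ester 10 by partial reduction. The ester is preferred as the carrier of the arm through the earlier steps because a secondary alcohol would complicate the copper coupling and the thermal rearrangement. The forward addition has nothing to control: racemic 13 is sufficient.

Ring B allyl group (10 from 9, 9 from 7 via 8). After removal of the benzyl group (10 to 9), the b4–C7 bond is cut by a retro-Claisen step that returns the allyl group to the b5 oxygen in ether 7; the forward shift passes through dienone 8. Direct C-allylation of a phenol would not distinguish b4 from b2. The [3,3] shift must go to b4 because the other ortho carbon, b6, carries the methoxy group. The allyl ether in 7 also protects the b5 oxygen during diaryl ether formation, so it does two jobs.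

Diaryl ether (7 from 3 and 6). The a6–O bond is cut, giving aryl bromide 3 and phenol 6. Ring A is chosen as the halide because one bromination installs the halogen at the correct carbon. Ring B is chosen as the phenol because it derives from a symmetric diol. The forward coupling must join two ortho-methoxylated partners under copper catalysis without disturbing the ester or the allyl ether.

Building blocks (3 from 2 from 1; 6 from 4 and 5). Bromide 3 comes from ester 2 by bromination ortho to the methoxy group (the para position is occupied by the chain), and 2 comes from acid 1 by esterification. Phenol 6 comes from mono-O-allylation of symmetric 2-methoxyresorcinol 4 with allyl bromide 5. The only demand here is stopping at the mono-ether.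

## Roads not taken

Alternative 1: photo-Fries transposition of a macrolactone. The cut is the b4–C7 bond, which leads back to the 15-membered aryl ester A1, in which a C7 carboxyl acylates the b5 oxygen and C3 is masked as a dioxolane. In the forward sense, ultraviolet irradiation of A1 would break the aryl ester O–acyl bond and recombine the radical pair at the neighbouring carbon b4 to give the ortho-hydroxyaryl ketone A2. Its merits are real: the ring is first closed by acylation of a phenol, which is more dependable than a macrocyclic metathesis, the acyl group protects the b5 oxygen until the rearrangement frees it, and only b4 is available as an ortho terminus. Its weak points are that the rearrangement turns a meta-bridged ring B into the more strained para-bridged one through a caged radical pair. Escape from the cage, decarbonylation and migration to the free para carbon b2 are the usual competing paths, and both arenes absorb in the same region. After the key step the C7 carbonyl must be reduced to CH2 and the ketal removed, and C3 must stay protected throughout. In comparison, this road has the better ring closure on paper and needs no phenol protecting group. The chosen plan sets against it a thermal, catalytic closure that is driven by loss of a gas, and a two-step endgame with no redox correction at C7.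

Alternative 2: [3+3] annulation that makes ring A and the macrocycle together. The cut runs through the a2–a3 and a5–a6 bonds of ring A and leads back to A3, an aryloxyacetone on the b1 oxygen tethered through the ketal-protected chain to a 2-alkylmalondialdehyde. In the forward sense, secondary amine and acid catalysis would condense both α-carbons of the ketone with the two formyl groups and aromatise to the macrocyclic phenol A4, which carries OH in place of the a1 methoxy group. Its merit is that there is no diaryl ether coupling at all, because the ring A oxygen bond exists before ring A does. On this point the alternative is better than the chosen plan, whose copper coupling joins two hindered partners. Its weak points are that the ketone must react at its methyl carbon and at its aryloxymethylene carbon, in that pairing, with an electrophile that exists mainly as an unreactive enol. The first C–C bond is a reversible aldol macrocyclisation that competes with intermolecular condensation, the precursor needs a malondialdehyde at the end of a protected chain, and three steps remain after the key step (O-methylation, ketal removal, debenzylation). In comparison, the chosen plan is shorter, uses only reaction types with firm precedent, and closes the ring irreversibly. Its cost is the hindered copper coupling that this alternative avoids.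

Alternative 3: pyrone–ynol ether Diels–Alder macrocyclisation. The cut runs through the a4–a5 and a1–a6 bonds and leads back to A5, a 6-alkyl-3-methoxy-2-pyrone whose chain ends in ring B carrying an ethynyl ether on b1 and a methoxymethyl ether on b5. In the forward sense, heating would bring about an intramolecular [4+2] cycloaddition followed by decarboxylation, giving the methoxymethyl ether A6 of the natural product. Its merits are that ring A, the diaryl ether and the macrocycle arise together, that polarity (the nucleophilic terminal alkyne carbon meets the electrophilic pyrone C6) and the tether favour the same regiochemistry, and that decarboxylation makes the step irreversible. Only one deprotection separates A6 from 16, which is better than the two-step endgame of the chosen plan. Its weak points are that aryl ethynyl ethers are made by strong-base eliminations that clash with the ketone and the pyrone, and that they are thermally fragile at the temperatures pyrone cycloadditions need. The cycloaddition must pass through a macrocyclic transition state at high dilution, and the substituted pyrone is itself a multi-step target. In comparison, the chosen plan sets against the shorter endgame of this road its stable precursors, which are assembled from cheap arenes and two allyl units.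

Key step: step 9

Remark on the chemistry: C3 of 13 and 14 is racemic, and C5=C6 of 14 and 15 is drawn E although a mixture of geometries is expected. Both elements disappear before 16, which is achiral.

## Route

Step 1
Reactants: 1 3-(4-methoxyphenyl)propanoic acid
Product: 2 methyl 3-(4-methoxyphenyl)propanoate
Conditions: MeOH, H2SO4 (cat.), reflux
Reagents that add atoms: methanol, CO
Why: Fischer esterification driven by methanol as solvent; it turns the acid into a neutral carrier that should survive steps 2 and 4 to 6.

Step 2
Reactants: 2 methyl 3-(4-methoxyphenyl)propanoate
Product: 3 methyl 3-(3-bromo-4-methoxyphenyl)propanoate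
Conditions: NBS, MeCN, 0 °C to rt, dark
Reagents that add atoms: N-bromosuccinimide, O=C1CCC(=O)N1Br
Why: Electrophilic aromatic bromination; methoxy is the strongest director and its para position is occupied by the side chain, so bromine should enter ortho to it, while the polar solvent in the dark suppresses benzylic radical bromination.

Step 3
Reactants: 4 2-methoxyresorcinol (2-methoxybenzene-1,3-diol); 5 allyl bromide
Product: 6 3-(allyloxy)-2-methoxyphenol
Conditions: K2CO3, acetone, reflux (4 in excess, 5 limiting)
Reagents that add atoms: none
Why: Williamson mono-etherification of a symmetric diol with the halide as limiting reagent; unreacted 4 should be removable by aqueous extraction and the neutral bis-ether by chromatography.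

Step 4
Reactants: 3 methyl 3-(3-bromo-4-methoxyphenyl)propanoate; 6 3-(allyloxy)-2-methoxyphenol
Product: 7 methyl 3-{3-[3-(allyloxy)-2-methoxyphenoxy]-4-methoxyphenyl}propanoate
Conditions: CuI (10 mol%), N,N-dimethylglycine hydrochloride (30 mol%), Cs2CO3, 1,4-dioxane, 100 °C
Reagents that add atoms: none
Why: Ullmann diaryl ether synthesis under amino acid-accelerated copper catalysis; only one phenol is free because the other oxygen is masked as the allyl ether, and the methyl ester and the allyl ether should be inert to Cs2CO3 in dioxane at this temperature.

Step 5
Reactants: 7 methyl 3-{3-[3-(allyloxy)-2-methoxyphenoxy]-4-methoxyphenyl}propanoate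
Product: 9 methyl 3-{3-[4-allyl-3-hydroxy-2-methoxyphenoxy]-4-methoxyphenyl}propanoate, via ortho-allyl cyclohexadienone 8 (not isolated)
Conditions: PhNEt2, 190 °C
Reagents that add atoms: none
Why: Aromatic Claisen rearrangement; the concerted [3,3] shift to the only unsubstituted ortho carbon b4 gives dienone 8, which tautomerises to phenol 9, whereas attack at b6 (methoxy-bearing) cannot rearomatise and would need a slower second shift.

Step 6
Reactants: 9 methyl 3-{3-[4-allyl-3-hydroxy-2-methoxyphenoxy]-4-methoxyphenyl}propanoate
Product: 10 methyl 3-{3-[4-allyl-3-(benzyloxy)-2-methoxyphenoxy]-4-methoxyphenyl}propanoate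
Conditions: BnBr, K2CO3, n-Bu4NI (cat.), DMF, rt to 50 °C
Reagents that add atoms: benzyl bromide, BrCc1ccccc1
Why: Williamson etherification; the phenoxide between methoxy and allyl is hindered but should react with a benzylic halide under iodide catalysis, and benzyl is chosen because the final hydrogenation removes it at no extra cost.

Step 7
Reactants: 10 methyl 3-{3-[4-allyl-3-(benzyloxy)-2-methoxyphenoxy]-4-methoxyphenyl}propanoate
Product: 11 3-{3-[4-allyl-3-(benzyloxy)-2-methoxyphenoxy]-4-methoxyphenyl}propanal
Conditions: i-Bu2AlH (1.1 equiv), CH2Cl2, −78 °C; MeOH, then aq. KNaC4H4O6
Reagents that add atoms: none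
Why: Partial reduction of an ester with one equivalent of i-Bu2AlH; the tetrahedral aluminium hemiacetal should persist at −78 °C and release the aldehyde only on quench, and isolated terminal alkenes are not hydroaluminated in the cold.

Step 8
Reactants: 11 3-{3-[4-allyl-3-(benzyloxy)-2-methoxyphenoxy]-4-methoxyphenyl}propanal; 12 allylmagnesium bromide (CH2=CHCH2MgBr)
Product: 13 1-{3-[4-allyl-3-(benzyloxy)-2-methoxyphenoxy]-4-methoxyphenyl}hex-5-en-3-ol (racemic)
Conditions: Et2O/THF, −78 to 0 °C; aq. NH4Cl
Reagents that add atoms: none
Why: Grignard allylation of an aldehyde; no control is sought at the new C3 stereocentre because the carbinol is oxidised in step 10, so racemic 13 suffices.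

Step 9
Reactants: 13 1-{3-[4-allyl-3-(benzyloxy)-2-methoxyphenoxy]-4-methoxyphenyl}hex-5-en-3-ol (racemic)
Product: 14 macrocyclic alkene carbinol (15-membered oxa-meta,para-cyclophane; C5=C6 drawn E; C3 carbinol racemic; b5 oxygen as benzyl ether)
Conditions: (H2IMes)(PCy3)Cl2Ru=CHPh (second-generation Grubbs catalyst, 10 mol%), 1,4-benzoquinone (20 mol%), CH2Cl2 (1 mM), 40 °C
Reagents that add atoms: none
Why: Ring-closing olefin metathesis by the Chauvin mechanism: the ruthenium benzylidene exchanges with one monosubstituted alkene of 13, the resulting alkylidene undergoes intramolecular [2+2] cycloaddition with the other terminal alkene, and cycloreversion of the ruthenacyclobutane releases 14 and a ruthenium methylidene that propagates the catalytic cycle. The closest known reaction type is macrocyclic ring-closing metathesis of α,ω-dienes to 14- to 16-membered cycloalkenes and cyclophanes with this catalyst at millimolar concentration. The single new ring, the 15-membered cyclophane, is closed end to end at C5=C6, with the diaryl ether oxygen acting as a hinge that already holds the two arms on the same side. No stereocentre is formed; C3 stays racemic and the alkene geometry is left uncontrolled because steps 10 and 11 erase both. The first selectivity needed is cyclisation over oligomerisation, which high dilution, escape of ethylene and two unhindered terminal alkenes should secure, and open-chain oligomers can re-enter the cycle by secondary metathesis. The second is positional integrity of the alkenes, which the CH2 spacer on each side and 1,4-benzoquinone as a scavenger of ruthenium hydrides should secure. The free secondary alcohol and the benzyl ether are tolerated by the catalyst, and C3 as a carbinol keeps an enolisable β,γ-unsaturated ketone out of the closure.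

Step 10
Reactants: 14 macrocyclic alkene carbinol
Product: 15 macrocyclic β,γ-unsaturated ketone (C3 ketone of 14; C5=C6 and the benzyl ether retained)
Conditions: Dess–Martin periodinane, CH2Cl2, 0 °C to rt
Reagents that add atoms: none
Why: Dess–Martin oxidation of a secondary alcohol under near-neutral conditions; the benzyl ether and the electron-rich arenes should be untouched, and any drift of C5=C6 into conjugation with the new ketone is harmless because step 11 saturates either isomer.

Step 11
Reactants: 15 macrocyclic β,γ-unsaturated ketone
Product: 16 juglanin A
Conditions: H2 (1 atm), Pd/C (10%), EtOAc/EtOH, rt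
Reagents that add atoms: none
Why: Heterogeneous catalytic hydrogenation should reduce the disubstituted alkene and hydrogenolyse the benzyl ether in one operation; the non-benzylic dialkyl ketone, the aryl methyl ethers and the diaryl ether are inert under these conditions.

## Compound list

1 | 3-(4-methoxyphenyl)propanoic acid | COc1ccc(CCC(=O)O)cc1 | starting material
2 | methyl 3-(4-methoxyphenyl)propanoate | COC(=O)CCc1ccc(OC)cc1 | intermediate
3 | methyl 3-(3-bromo-4-methoxyphenyl)propanoate | COC(=O)CCc1ccc(OC)c(Br)c1 | intermediate
4 | 2-methoxyresorcinol (2-methoxybenzene-1,3-diol) | COc1c(O)cccc1O | starting material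
5 | allyl bromide | C=CCBr | starting material
6 | 3-(allyloxy)-2-methoxyphenol | COc1c(O)cccc1OCC=C | intermediate
7 | methyl 3-{3-[3-(allyloxy)-2-methoxyphenoxy]-4-methoxyphenyl}propanoate | COC(=O)CCc1ccc(OC)c(Oc2cccc(OCC=C)c2OC)c1 | intermediate
8 | methyl 3-{3-[(4-allyl-2-methoxy-3-oxocyclohexa-1,5-dien-1-yl)oxy]-4-methoxyphenyl}propanoate (Claisen dienone, racemic, not isolated) | COC(=O)CCc1ccc(OC)c(OC2=C(OC)C(=O)C(CC=C)C=C2)c1 | intermediate
9 | methyl 3-{3-[4-allyl-3-hydroxy-2-methoxyphenoxy]-4-methoxyphenyl}propanoate | COC(=O)CCc1ccc(OC)c(Oc2ccc(CC=C)c(O)c2OC)c1 | intermediate
10 | methyl 3-{3-[4-allyl-3-(benzyloxy)-2-methoxyphenoxy]-4-methoxyphenyl}propanoate | COC(=O)CCc1ccc(OC)c(Oc2ccc(CC=C)c(OCc3ccccc3)c2OC)c1 | intermediate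
11 | 3-{3-[4-allyl-3-(benzyloxy)-2-methoxyphenoxy]-4-methoxyphenyl}propanal | O=CCCc1ccc(OC)c(Oc2ccc(CC=C)c(OCc3ccccc3)c2OC)c1 | intermediate
12 | allylmagnesium bromide | C=CC[Mg]Br | starting material
13 | 1-{3-[4-allyl-3-(benzyloxy)-2-methoxyphenoxy]-4-methoxyphenyl}hex-5-en-3-ol (racemic) | COc1ccc(CCC(O)CC=C)cc1Oc1ccc(CC=C)c(OCc2ccccc2)c1OC | intermediate
14 | macrocyclic alkene carbinol (C5=C6 drawn E, C3 carbinol racemic, b5 benzyl ether) | COc1ccc(CCC(O)C/C=C/C2)cc1Oc1ccc2c(OCc3ccccc3)c1OC | intermediate
15 | macrocyclic β,γ-unsaturated ketone (C3 ketone, C5=C6 drawn E, b5 benzyl ether) | COc1ccc(CCC(=O)C/C=C/C2)cc1Oc1ccc2c(OCc3ccccc3)c1OC | intermediate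
16 | juglanin A | COc1ccc2cc1Oc1ccc(c(O)c1OC)CCCCC(=O)CC2 | target

## Step count and least certain steps

Total step count: 11. Longest linear sequence: 10 steps (1 to 16 through steps 1, 2 and 4 to 11); the ring B branch (4 to 6, step 3) joins at step 4.

Step 9 (key step). The transition state must already bend the para-bridged ring B, so intermolecular metathesis may overtake closure and lead to cyclodimerisation and oligomerisation. Ruthenium hydrides may also move the ring B allyl double bond into conjugation with the arene, after which closure would expel propene and contract the ring by one carbon. The fallback forms C5=C6 intermolecularly and closes the ring at the diaryl ether instead; it sets out from 3 and 6 and returns at 14. On the ring A side, reduction of 3 with i-Bu2AlH at −78 °C should give 3-(3-bromo-4-methoxyphenyl)propanal F1 as the aldehyde, and addition of 12 to F1 should give racemic 1-(3-bromo-4-methoxyphenyl)hex-5-en-3-ol F2 as the homoallylic carbinol. On the ring B side, pivaloylation of 6 (pivaloyl chloride, Et3N, DMAP) should give 3-(allyloxy)-2-methoxyphenyl pivalate F3 with the b1 oxygen masked. Claisen rearrangement of F3 (PhNEt2, 190 °C) should give 4-allyl-3-hydroxy-2-methoxyphenyl pivalate F4 with the allyl group on b4. Benzylation of F4 (BnBr, K2CO3, acetone) should give 4-allyl-3-(benzyloxy)-2-methoxyphenyl pivalate F5 as the fully protected arene, and methanolysis of F5 (NaOMe, MeOH) should give 4-allyl-3-(benzyloxy)-2-methoxyphenol F6 with the b1 phenol free. Cross-metathesis of F2 with F6 ((H2IMes)(PCy3)Cl2Ru=CHPh, CH2Cl2, 40 °C, one partner in excess) should give (E)-1-(3-bromo-4-methoxyphenyl)-7-[2-(benzyloxy)-4-hydroxy-3-methoxyphenyl]hept-5-en-3-ol F7 as the open-chain bromophenol. Intramolecular Ullmann etherification of F7 under high dilution (CuO, K2CO3, pyridine, 150 °C) should then close the a6–O bond and deliver 14.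

Step 4. Oxidative addition of the electron-rich, ortho-methoxylated aryl bromide to copper and exchange with the equally hindered phenoxide may both be slow, so protodebromination and catalyst decay may win. The fallback reverses the roles of the ring A partner in an oxidative Chan–Lam coupling; it sets out from 3 and returns at 7. Miyaura borylation of 3 (B2pin2, Pd(dppf)Cl2, KOAc, 1,4-dioxane, 80 °C) should give methyl 3-[4-methoxy-3-(4,4,5,5-tetramethyl-1,3,2-dioxaborolan-2-yl)phenyl]propanoate F8 as the pinacol boronate. Oxidative removal of pinacol from F8 (NaIO4, NH4OAc, acetone/H2O) should give [2-methoxy-5-(3-methoxy-3-oxopropyl)phenyl]boronic acid F9 as the free boronic acid, and coupling of F9 with 6 (Cu(OAc)2, pyridine, 4 Å molecular sieves, CH2Cl2, air, rt) should give 7.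

Step 7. The aluminium hemiacetal may collapse before the quench and expose the aldehyde to a second hydride, giving over-reduction. The fallback separates the two redox events; it sets out from 10 and returns at 11. Full reduction with LiAlH4 (THF, 0 °C) should give 3-{3-[4-allyl-3-(benzyloxy)-2-methoxyphenoxy]-4-methoxyphenyl}propan-1-ol F10 as the primary alcohol, and Parikh–Doering oxidation of F10 (SO3·pyridine, DMSO, Et3N) should give 11.

Step 3. The first allylation hardly changes the reactivity of the second hydroxyl, so double allylation may erode the mono-ether. The fallback moves the desymmetrisation into the coupling, where the cheap diol can be used in large excess; it sets out from 3 and 4 and returns at 7. Copper-catalysed coupling of 3 with excess 4 (CuI, N,N-dimethylglycine hydrochloride, Cs2CO3, 1,4-dioxane, 100 °C) should give methyl 3-[3-(3-hydroxy-2-methoxyphenoxy)-4-methoxyphenyl]propanoate F11 as the mono-arylated diol, and O-allylation of F11 with 5 (K2CO3, acetone, reflux) should give 7.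

## Further compounds

F1 | step 9 | 3-(3-bromo-4-methoxyphenyl)propanal | O=CCCc1ccc(OC)c(Br)c1
F2 | step 9 | 1-(3-bromo-4-methoxyphenyl)hex-5-en-3-ol (racemic) | C=CCC(O)CCc1ccc(OC)c(Br)c1
F3 | step 9 | 3-(allyloxy)-2-methoxyphenyl pivalate | COc1c(OCC=C)cccc1OC(=O)C(C)(C)C
F4 | step 9 | 4-allyl-3-hydroxy-2-methoxyphenyl pivalate | COc1c(O)c(CC=C)ccc1OC(=O)C(C)(C)C
F5 | step 9 | 4-allyl-3-(benzyloxy)-2-methoxyphenyl pivalate | COc1c(OCc2ccccc2)c(CC=C)ccc1OC(=O)C(C)(C)C
F6 | step 9 | 4-allyl-3-(benzyloxy)-2-methoxyphenol | COc1c(OCc2ccccc2)c(CC=C)ccc1O
F7 | step 9 | (E)-1-(3-bromo-4-methoxyphenyl)-7-[2-(benzyloxy)-4-hydroxy-3-methoxyphenyl]hept-5-en-3-ol (racemic) | COc1ccc(CCC(O)C/C=C/Cc2ccc(O)c(OC)c2OCc3ccccc3)cc1Br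
F8 | step 4 | methyl 3-[4-methoxy-3-(4,4,5,5-tetramethyl-1,3,2-dioxaborolan-2-yl)phenyl]propanoate | COC(=O)CCc1ccc(OC)c(B2OC(C)(C)C(C)(C)O2)c1
F9 | step 4 | [2-methoxy-5-(3-methoxy-3-oxopropyl)phenyl]boronic acid | COC(=O)CCc1ccc(OC)c(B(O)O)c1
F10 | step 7 | 3-{3-[4-allyl-3-(benzyloxy)-2-methoxyphenoxy]-4-methoxyphenyl}propan-1-ol | OCCCc1ccc(OC)c(Oc2ccc(CC=C)c(OCc3ccccc3)c2OC)c1
F11 | step 3 | methyl 3-[3-(3-hydroxy-2-methoxyphenoxy)-4-methoxyphenyl]propanoate | COC(=O)CCc1ccc(OC)c(Oc2cccc(O)c2OC)c1
A1 | alternative 1 | 15-membered aryl ester macrolactone (C7 carboxyl on the b5 oxygen, C3 as ethylene ketal) | COc1ccc2cc1Oc1cccc(c1OC)OC(=O)CCCC1(OCCO1)CC2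
A2 | alternative 1 | 7-oxo-juglanin A ethylene ketal | COc1ccc2cc1Oc1ccc(c(O)c1OC)C(=O)CCCC1(OCCO1)CC2
A3 | alternative 2 | acyclic aryloxyacetone with tethered 2-alkylmalondialdehyde (C3 ketal, b5 benzyl ether) | CC(=O)COc1ccc(CCCCC2(OCCO2)CCC(C=O)C=O)c(OCc3ccccc3)c1OC
A4 | alternative 2 | macrocyclic ring A phenol (a1 hydroxy, C3 ketal, b5 benzyl ether) | Oc1ccc2cc1Oc1ccc(c(OCc3ccccc3)c1OC)CCCCC1(OCCO1)CC2
A5 | alternative 3 | 6-alkyl-3-methoxy-2-pyrone tethered to the ring B ethynyl ether (b5 methoxymethyl ether) | COc1ccc(CCC(=O)CCCCc2ccc(OC#C)c(OC)c2OCOC)oc1=O
A6 | alternative 3 | juglanin A methoxymethyl ether | COc1ccc2cc1Oc1ccc(c(OCOC)c1OC)CCCCC(=O)CC2
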